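Assumption: (−)-α-thujone (the cedar-leaf-oil ketone; the commercial α/β mixture converges in step 1) counts as a cheap commercial starting material. Positions are given in daucane numbering: C-1 quaternary methyl carbon, C-2 and C-6 ester carbinols, C-4 tertiary carbinol, C-5 ring-fusion CH.

**Retrosynthetic overview**
1. Target ⇒ triol by acylation of the two secondary alcohols with angelic acid (last step); the C-2 carbinol ⇒ C-2 ketone by hydride delivery directed by the C-4 hydroxyl.
2. Cycloheptene (the only ring that is built, closed last) ⇒ ring-closing metathesis of a C-1 allyl arm and a C-6 methallyl carbinol arm.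
3. C-6 carbinol ⇒ chelation-controlled methallylation of a β-hydroxy aldehyde.
4. Key disconnection: the C-4–O bond (and the C-6 aldehyde oxygen) ⇒ O2 plus the outer cyclopropane C–C bond of an allylated thujone silyl enol ether, via a cis-fused 1,2-dioxolane.
5. Allylated bicycle ⇒ (−)-α-thujone + allyl bromide; the cyclopentane is the thujone ring throughout, and its (1S,5R) centres become C-4 and C-5.

**Route**

Step 1
Reactants: 1 (−)-α-thujone; 2 allyl bromide
Product: 3 (1S,4R,5S)-4-methyl-4-(prop-2-en-1-yl)-1-(propan-2-yl)bicyclo[3.1.0]hexan-3-one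
Conditions: KOt-Bu, t-BuOH/THF, 0 °C; then 2, 0 °C to rt
Reagents that add atoms: allyl bromide (2), C=CCBr
Why: Thermodynamic enolate C-alkylation at the more substituted, methyl-bearing α-carbon (the CH2 side is neopentyl-like next to the isopropyl-bearing cyclopropane carbon); the allyl group enters anti to the cyclopropane CH2, so the methyl ends cis to it, and both thujone C-4 epimers converge through the planar enolate.

Step 2
Reactants: 3 (1S,4R,5S)-4-methyl-4-(prop-2-en-1-yl)-1-(propan-2-yl)bicyclo[3.1.0]hexan-3-one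
Product: 6 (1R,2R,5R)-5-hydroxy-2-methyl-3-oxo-2-(prop-2-en-1-yl)-5-(propan-2-yl)cyclopentane-1-carbaldehyde, via trimethylsilyl enol ether 4 (not isolated), via cis-fused 1,2-dioxolane 5 (not isolated)
Conditions: 1) TMSOTf, Et3N, CH2Cl2, 0 °C, then pentane filtration; 2) 9-mesityl-10-methylacridinium tetrafluoroborate (5 mol%), O2 (1 atm), MeCN, 450 nm LED, −20 °C; 3) Et3N, then KF (cat.), MeOH, 0 °C
Reagents that add atoms: dioxygen, O=O
Why: Proposed new method: aerobic photoredox ring-opening 1,3-dioxygenation of a cyclopropyl silyl enol ether followed by Kornblum–DeLaMare fragmentation; one-electron oxidation of the enol ether 4 puts spin on C-3, which is cyclopropylcarbinyl, so the outer C-4–CH2 bond opens (the kinetically preferred mode of bicyclo[3.1.0]hex-2-yl radicals) to a primary radical and a siloxyallyl cation, the radical takes up O2, the peroxyl is reduced by the acridinyl radical, and the peroxide anion closes on the cation terminus C-4, which it can only reach from the face the CH2 arm sits on, so the dioxolane 5 is cis-fused and the new C-4–O bond stands where the cyclopropane bond stood (this sets the tertiary carbinol); Et3N then removes a CH2–O proton to give the aldehyde and the C-4 alkoxide while the enol ether still masks the ketone, and methanolysis frees the ketone; the closest known reaction types are the thiyl-radical/O2 oxygenation of vinylcyclopropanes to 1,2-dioxolanes, the aerobic ring-opening oxygenation of cyclopropanols, and photocatalytic radical-cation endoperoxide syntheses.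

Step 3
Reactants: 6 (1R,2R,5R)-5-hydroxy-2-methyl-3-oxo-2-(prop-2-en-1-yl)-5-(propan-2-yl)cyclopentane-1-carbaldehyde; 7 3-bromo-2-methylprop-1-ene
Product: 8 (2R,3S,4R)-4-hydroxy-3-[(1S)-1-hydroxy-3-methylbut-3-en-1-yl]-2-methyl-2-(prop-2-en-1-yl)-4-(propan-2-yl)cyclopentan-1-one
Conditions: In powder, 7, THF/H2O (1:1), rt
Reagents that add atoms: 3-bromo-2-methylprop-1-ene (7), C=C(C)CBr
Why: Barbier-type allylation in which indium is chelated between the C-4 hydroxyl and the aldehyde oxygen, so the carbonyl oxygen is held toward O-4 and the methallyl group enters from the only open sector (between H-5 and C-1; the other is walled in by the two quaternary carbons), giving the (S)-carbinol; the hindered ketone is left alone.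

Step 4
Reactants: 8 (2R,3S,4R)-4-hydroxy-3-[(1S)-1-hydroxy-3-methylbut-3-en-1-yl]-2-methyl-2-(prop-2-en-1-yl)-4-(propan-2-yl)cyclopentan-1-one
Product: 9 (3R,3aS,4S,8aR)-3,4-dihydroxy-6,8a-dimethyl-3-(propan-2-yl)-3,3a,4,5,8,8a-hexahydroazulen-1(2H)-one
Conditions: second-generation Grubbs catalyst (H2IMes)(PCy3)Cl2Ru=CHPh (5 mol%), CH2Cl2 (5 mM), 40 °C
Reagents that add atoms: none
Why: Ring-closing metathesis of the monosubstituted and the 1,1-disubstituted alkene gives the trisubstituted cycloheptene; the two arms are trans on the cyclopentane, so closure gives the trans-fused hydroazulene without touching a stereocentre, and loss of ethene drives it.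

Step 5
Reactants: 9 (3R,3aS,4S,8aR)-3,4-dihydroxy-6,8a-dimethyl-3-(propan-2-yl)-3,3a,4,5,8,8a-hexahydroazulen-1(2H)-one
Product: 10 (1S,3R,3aS,4S,8aR)-6,8a-dimethyl-3-(propan-2-yl)-1,2,3,3a,4,5,8,8a-octahydroazulene-1,3,4-triol
Conditions: Me4NBH(OAc)3, MeCN/AcOH (1:1), −20 °C to rt
Reagents that add atoms: none
Why: Evans–Saksena hydroxyl-directed reduction, in which the borohydride exchanges onto the C-4 hydroxyl and delivers hydride inside the molecule to the same face of the C-2 ketone, giving the C-2 alcohol trans to the C-4 hydroxyl (the 2α-alcohol); the reagent does not reduce the ketone from outside and leaves the alkene.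

Step 6
Reactants: 10 (1S,3R,3aS,4S,8aR)-6,8a-dimethyl-3-(propan-2-yl)-1,2,3,3a,4,5,8,8a-octahydroazulene-1,3,4-triol; 11 angelic acid
Product: 13 (1S,3R,3aS,4S,8aR)-3-hydroxy-6,8a-dimethyl-3-(propan-2-yl)-1,2,3,3a,4,5,8,8a-octahydroazulene-1,4-diyl bis[(2Z)-2-methylbut-2-enoate], via 4-monoangelate 12 (not isolated)
Conditions: 11, 2,4,6-Cl3C6H2COCl, Et3N, toluene, rt; then 10, 80 °C
Reagents that add atoms: angelic acid (11), C/C=C(/C)C(=O)O
Why: Yamaguchi-type mixed-anhydride esterification acylates the two secondary alcohols while the tertiary C-4 hydroxyl stays free; no carbinol centre is touched, and the DMAP-free conditions keep the (Z)-geometry of the angelate.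

**Compound list**
1 | (−)-α-thujone, (1S,4R,5R)-4-methyl-1-(propan-2-yl)bicyclo[3.1.0]hexan-3-one | CC(C)[C@]12CC(=O)[C@H](C)[C@H]1C2 | starting material
2 | allyl bromide (3-bromoprop-1-ene) | C=CCBr | starting material
3 | (1S,4R,5S)-4-methyl-4-(prop-2-en-1-yl)-1-(propan-2-yl)bicyclo[3.1.0]hexan-3-one (allyl trans to the cyclopropane CH2) | CC(C)[C@]12CC(=O)[C@](C)(CC=C)[C@H]1C2 | intermediate
4 | trimethyl{[(1S,4R,5S)-4-methyl-4-(prop-2-en-1-yl)-1-(propan-2-yl)bicyclo[3.1.0]hex-2-en-3-yl]oxy}silane | CC(C)[C@]12C=C(O[Si](C)(C)C)[C@](C)(CC=C)[C@H]1C2 | intermediate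
5 | cis-fused 1,2-dioxolane: 4-methyl-4-(prop-2-en-1-yl)-6a-(propan-2-yl)-5-(trimethylsilyloxy)-3,3a,4,6a-tetrahydrocyclopenta[c][1,2]dioxole (O–O bridges C-4 and the former cyclopropane CH2; allyl trans to the CH2O arm) | CC(C)[C@]12C=C(O[Si](C)(C)C)[C@](C)(CC=C)[C@H]1COO2 | intermediate
6 | (1R,2R,5R)-5-hydroxy-2-methyl-3-oxo-2-(prop-2-en-1-yl)-5-(propan-2-yl)cyclopentane-1-carbaldehyde | CC(C)[C@]1(O)CC(=O)[C@](C)(CC=C)[C@H]1C=O | intermediate
7 | 3-bromo-2-methylprop-1-ene | C=C(C)CBr | starting material
8 | (2R,3S,4R)-4-hydroxy-3-[(1S)-1-hydroxy-3-methylbut-3-en-1-yl]-2-methyl-2-(prop-2-en-1-yl)-4-(propan-2-yl)cyclopentan-1-one | CC(C)[C@]1(O)CC(=O)[C@](C)(CC=C)[C@H]1[C@@H](O)CC(C)=C | intermediate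
9 | (3R,3aS,4S,8aR)-3,4-dihydroxy-6,8a-dimethyl-3-(propan-2-yl)-3,3a,4,5,8,8a-hexahydroazulen-1(2H)-one | CC(C)[C@]1(O)CC(=O)[C@]2(C)CC=C(C)C[C@H](O)[C@@H]12 | intermediate
10 | (1S,3R,3aS,4S,8aR)-6,8a-dimethyl-3-(propan-2-yl)-1,2,3,3a,4,5,8,8a-octahydroazulene-1,3,4-triol | CC(C)[C@]1(O)C[C@H](O)[C@]2(C)CC=C(C)C[C@H](O)[C@@H]12 | intermediate
11 | angelic acid, (2Z)-2-methylbut-2-enoic acid | C/C=C(/C)C(=O)O | starting material
12 | (1S,3R,3aS,4S,8aR)-1,3-dihydroxy-6,8a-dimethyl-3-(propan-2-yl)-1,2,3,3a,4,5,8,8a-octahydroazulen-4-yl (2Z)-2-methylbut-2-enoate | C/C=C(/C)C(=O)O[C@H]1CC(C)=CC[C@@]2(C)[C@@H](O)C[C@@](O)(C(C)C)[C@H]12 | intermediate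
13 | (1S,3R,3aS,4S,8aR)-3-hydroxy-6,8a-dimethyl-3-(propan-2-yl)-1,2,3,3a,4,5,8,8a-octahydroazulene-1,4-diyl bis[(2Z)-2-methylbut-2-enoate] | C/C=C(/C)C(=O)O[C@H]1CC(C)=CC[C@@]2(C)[C@@H](OC(=O)/C(C)=C\C)C[C@@](O)(C(C)C)[C@H]12 | target

**Step count**
Total steps: 6. Longest linear sequence: 6 steps (1 to 13).

**Three steps most likely to fail**

Step 2 (the proposed new step). The risks are oxygenation at C-3 before the ring opens, over-oxidation of 5, and cleavage of the inner cyclopropane bond. The fallback uses known reactions, sets out from 3 and comes back at 6. PhNMe3Br3 (THF, 0 °C) brominates the only enolisable position to give the α-bromo ketone F1. Bu3SnH/AIBN under air (toluene, 80 °C, then PPh3) sends the α-keto radical through the same cyclopropylcarbinyl opening and traps the primary radical with O2, giving the hydroxymethyl enone F2. PhCHO with catalytic KOt-Bu (THF, 0 °C) adds the hemiacetal oxygen to C-4 from the CH2O arm (tethered oxa-Michael addition), giving the cis-fused benzylidene acetal F3. Aqueous AcOH (80%, 40 °C) releases the keto diol F4, and TEMPO/PhI(OAc)2 (CH2Cl2) oxidises its primary alcohol to 6.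

Step 3. The risks are the diastereoselectivity at C-6 and the rate at an aldehyde flanked by two quaternary carbons. The fallback goes from 6 straight to 8 and replaces chelate control by reagent control: (−)-B-(2-methylallyl)diisopinocampheylborane (from (+)-α-pinene), Et2O, −78 °C, then NaBO3 work-up. This reagent attacks the Si face of aldehydes, which is the face needed here, and it does not touch the ketone at low temperature. No new compound is made (none F0).

Step 6. The risks are incomplete acylation of the neopentyl-type C-2 alcohol and Z to E drift of the angelate. The fallback goes from 10 to 13 and builds the angelates on the molecule. Esterification with 2-[bis(2,2,2-trifluoroethoxy)phosphoryl]propanoic acid (EDC·HCl, DMAP, CH2Cl2) gives the bis(phosphonopropanoate) F5. KN(SiMe3)2/18-crown-6 and acetaldehyde (THF, −78 °C; Still–Gennari olefination) then form both (Z)-2-methylbut-2-enoates and give 13.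

**Further compounds**
F1 | step 2 | 2-bromo-4-methyl-4-(prop-2-en-1-yl)-1-(propan-2-yl)bicyclo[3.1.0]hexan-3-one (both C-2 bromide epimers; other centres as in 3) | CC(C)[C@]12C(Br)C(=O)[C@](C)(CC=C)[C@H]1C2
F2 | step 2 | (4S,5R)-4-(hydroxymethyl)-5-methyl-5-(prop-2-en-1-yl)-3-(propan-2-yl)cyclopent-2-en-1-one | CC(C)C1=CC(=O)[C@](C)(CC=C)[C@H]1CO
F3 | step 2 | cis-fused benzylidene acetal of F4: 5-methyl-2-phenyl-5-(prop-2-en-1-yl)-7a-(propan-2-yl)hexahydrocyclopenta[d][1,3]dioxin-6-one (acetal carbon unassigned) | CC(C)[C@]12CC(=O)[C@](C)(CC=C)[C@H]1COC(c3ccccc3)O2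
F4 | step 2 | (2R,3S,4R)-4-hydroxy-3-(hydroxymethyl)-2-methyl-2-(prop-2-en-1-yl)-4-(propan-2-yl)cyclopentan-1-one | CC(C)[C@]1(O)CC(=O)[C@](C)(CC=C)[C@H]1CO
F0 | step 3 | none | none
F5 | step 6 | 1,4-bis{2-[bis(2,2,2-trifluoroethoxy)phosphoryl]propanoate} of triol 10 (phosphonate α-carbons unassigned) | CC(C)[C@]1(O)C[C@H](OC(=O)C(C)P(=O)(OCC(F)(F)F)OCC(F)(F)F)[C@]2(C)CC=C(C)C[C@H](OC(=O)C(C)P(=O)(OCC(F)(F)F)OCC(F)(F)F)[C@@H]12
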